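Two questions carry these flasks: how far apart do the two hands run, and how many turnovers does each flask give them?

| setting | oak | elm | ash | autumn | dusk | midnight | winter |
|---|---|---|---|---|---|---|---|
| G | 0.20 mM | 0.20 mM | 0.30 mM | 0.20 mM | 0.20 mM | 0.20 mM | 0.20 mM |
| Z | 0.20 mM | 0.20 mM | 0.30 mM | 0.20 mM | 0.20 mM | 0.20 mM | 0.20 mM |
| D | 0.40 mM | 0.90 mM | 0.60 mM | 0.600 mM | 0.600 mM | 0.600 mM | 0.600 mM |
| temperature | 35 °C | 60 °C | 35 °C | 40 °C | 60 °C |  | 80 °C |
| remark | run made earlier | run made earlier | run made earlier |  |  | at 40 °C until 30 s, from then on at 80 °C |  |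
| time |  |  |  | 2.5 min | 2.5 min | 2.5 min | 2.5 min |

| run | time / s | Q / % | J / % |
|---|---|---|---|
| oak | 20.0 | 15.6 | 12.3 |
| oak | 40.0 | 24.9 | 22.1 |
| oak | 60.0 | 29.7 | 27.0 |
| oak | 80.0 | 32.1 | 30.1 |
| oak | 90.0 | 35.6 | 30.0 |
| oak | 120 | 36.1 | 33.1 |
| elm | 10.0 | 40.3 | 35.3 |
| elm | 15.0 | 42.6 | 40.9 |
| elm | 20.0 | 43.8 | 45.1 |
| elm | 30.0 | 47.3 | 48.0 |
| elm | 40.0 | 47.4 | 49.7 |
| ash | 10.0 | 13.6 | 9.7 |
| ash | 20.0 | 20.8 | 19.2 |
| ash | 30.0 | 26.2 | 22.8 |
| ash | 60.0 | 36.1 | 31.3 |
| ash | 120 | 41.0 | 39.2 |

(each reading ± 1 percentage point)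

- D is single-handed; G and Z are mirror images of each other, charged as a racemate, each of them at the stated concentration
- the analysis behind the earlier runs scatters by 1 percentage point, standard deviation
- steps that have been proposed: D + G -> Q; D + Z -> J; G <-> X; Z <-> X; Q <-> J
- the handed part of D does not stay in what it makes, so the products of the two hands are mirror images too

- the flask with the highest share of Q in all that became Q or J ("all alike" if they lie within 1.5 percentage points) (autumn / dusk / midnight / winter / all alike)
- share of Q in all that became Q or J, autumn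
- share of Q in all that became Q or J, dusk
- share of Q in all that became Q or J, midnight
- share of Q in all that became Q or J, winter

How far apart? In the ash run the part of G left is 1−2Q, and likewise 1−2J for Z. The ratio of their logarithms at 30.0 s therefore reads a selectivity factor s = 1.22, G over Z, with the scatter of the readings in it.

How many turnovers? The ash run charges D equal to G and Z together, so with x = Q+J, second-order kinetics gives x/(1−x) = k·D₀·t. That reads k = 53.4 M⁻¹ s⁻¹ at 35 °C. The elm reading at 10.0 s gives 200 M⁻¹ s⁻¹ at 60 °C, more, so the ash value is a low figure for autumn at 40 °C. In autumn D is in excess, and its floor is Δ = 0.200 mM. Integrating, with D ending near Δ, gives n = kΔt + ln(D₀/Δ). Autumn's turnover count is n = 2.70, the natural logarithm of substrate charged over substrate left.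

What survives of the gap? Splitting n between the hands in the ratio s, and leaving out the proposed steps through X and Q ⇌ J, our estimate for autumn's share of Q is 51.0%, and it carries the scatter of the one reading s. That is 0.98 percentage points above even, less than the margin 1.5 points. For dusk at 60 °C, the elm k gives n = 7.11, and the same split, with s held at the ash reading, gives 50.0%. We have no reading for midnight or winter at 80 °C, so carrying s over to them is an assumption, and on it we say alike.

The forecast says all alike: autumn 50.7% (50.2% to 51.4%), dusk 50%, midnight 50%, winter 50%. Its ground: “I therefore see no racemization through X and no Q↔J exchange, just plain kinetic resolution with excess D.” Our estimate stands above its autumn figure, with the same verdict.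

The simulation gives all alike: autumn 49.5%, dusk 50.0%, midnight 50.0%, winter 50.0%.

    D + G → Q (k = 890 M⁻¹ s⁻¹, Ea = 53.0 kJ mol⁻¹)
    D + Z → J (k = 310 M⁻¹ s⁻¹, Ea = 37.0 kJ mol⁻¹)
    G ⇌ X (K = 1.90, k = 0.0260 s⁻¹, Ea = 89.0 kJ mol⁻¹, ΔH = −4.00 kJ mol⁻¹)
    Z ⇌ X (K = 1.90, k = 0.0260 s⁻¹, Ea = 89.0 kJ mol⁻¹, ΔH = −4.00 kJ mol⁻¹)
    Q ⇌ J (k = 0.190 s⁻¹, Ea = 78.0 kJ mol⁻¹)
    (constants at 80 °C)

Autumn's conversion 96.1% is 3.25 turnovers, more than our 2.70. Autumn is still moving slightly: at ten times the time its share is 50.0%. Midnight, at 99.8% or 6.28 turnovers, has come to rest: ten times the time leaves 50.0%, with D at 33.3% of its charge.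

For the neighbour flask, midnight left until 10 min, the ash k gives 7.50 turnovers, so 0.0553% of the substrate left. The simulated flask shows G at 0%, Z at 0% and a share of 50.0%.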